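**Plan**
- Cuts: O2–C3 (ring B) and C4–C4a give enyne 14 and monocyclic vinyl triflate 34. Ring A of 34 is opened at C5–C6 to keto lactone 30. In 14, C11–CH3 and C11–C10 are cut back to oxolane ester 6, and O1'–C5' of ring C is cut last.
- Feature behind the key step: C5', C4', C3' with its methyl, C2' and C11 are the six carbons of L-isoleucine and carry its (2S,3S) centres at C2' and C3'. Ring C therefore lacks only the bond from the C2' oxygen to the C5' methyl, whose hydrogens sit 1,5 to that oxygen.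
- Forward: ring C (steps 1–3), chain growth to 14 (steps 4–8). Separately, a temporary lactone ring (step 14) carries the diol and is turned into carbocyclic ring A (step 19). The halves are joined in step 22 and ring B closes last (step 23).
- Stereochemistry: C2' and C3' from L-isoleucine; C11 by chelation-controlled methyl addition; (E)-C9=C10 by trans-hydroalumination; C8a by an Evans aldol; C7 and C8 by dihydroxylation anti to the C8a side chain of the lactone, which becomes the all-cis C1/8-O/7-O pattern on ring A.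

Key step: step 3

Remark: atoms are numbered as in the isochromenone (C1, O2, C3–C8a), the side chain (C9–C11) and the oxolane (O1'–C5'); intermediates are described with these locants.

**Route**

Step 1
Reactants: 1 L-isoleucine
Product: 2 (2S,3S)-2-hydroxy-3-methylpentanoic acid
Conditions: NaNO2, 1 M H2SO4, H2O, 0 °C → rt
Reagents that add atoms: water, O
Why: Diazotisation of the α-amino acid (deaminative hydroxylation) should pass through an α-lactone, so two inversions leave C2' with net retention and C3' is not involved.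

Step 2
Reactants: 2 (2S,3S)-2-hydroxy-3-methylpentanoic acid
Product: 3 methyl (2S,3S)-2-hydroxy-3-methylpentanoate
Conditions: MeOH, H2SO4 (cat.), reflux
Reagents that add atoms: methanol, CO
Why: Fischer esterification, which touches neither stereocentre.

Step 3
Reactants: 3 methyl (2S,3S)-2-hydroxy-3-methylpentanoate
Product: 6 methyl (2S,3S)-3-methyloxolane-2-carboxylate, via hypoiodite 4 (not isolated), via iodo alcohol 5 (not isolated)
Conditions: PhI(OAc)2, I2, CH2Cl2, visible light (tungsten lamp), 15 °C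
Reagents that add atoms: none
Why: Acetyl hypoiodite formed in the flask should convert the C2' hydroxyl into hypoiodite 4, whose O–I bond is cleaved by visible light to an alkoxy radical; this abstracts a hydrogen from the C5' methyl through a six-membered chair-like transition state (1,5-hydrogen transfer), the primary radical takes up iodine to give 5, and the hydroxyl then displaces the iodide, helped by further oxidation at iodine. The closest known reaction type is the hypoiodite reaction (remote C–H etherification through an alkoxy radical), in which primary C–H donors are the least efficient class. Ring C closes by O1'–C5' bond formation in a 5-exo-tet mode. No stereocentre is created, and C2' and C3' lie outside the radical site and keep the configuration of L-isoleucine. The step needs site selectivity for the C5' hydrogens over the C4' and C3'-methyl hydrogens (reachable only through five-membered transition states) and over β-scission: the ester disfavours cleavage toward C11, its Z geometry keeps the OCH3 hydrogens out of reach, and a low temperature should favour hydrogen transfer over loss of a sec-butyl radical.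

Step 4
Reactants: 6 methyl (2S,3S)-3-methyloxolane-2-carboxylate
Product: 7 (2S,3S)-N-methoxy-N,3-dimethyloxolane-2-carboxamide
Conditions: Me(MeO)NH·HCl, iPrMgCl, THF, −20 °C
Reagents that add atoms: N,O-dimethylhydroxylamine hydrochloride, CNOC.Cl
Why: Aminolysis of the ester by the chloromagnesium amide (Weinreb amide formation) is fast at low temperature and should leave the α-alkoxy stereocentre untouched.

Step 5
Reactants: 7 (2S,3S)-N-methoxy-N,3-dimethyloxolane-2-carboxamide, 8 1,4-bis(trimethylsilyl)buta-1,3-diyne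
Product: 10 1-[(2S,3S)-3-methyloxolan-2-yl]-5-(trimethylsilyl)penta-2,4-diyn-1-one, via lithium diynide 9 (not isolated)
Conditions: 8, MeLi·LiBr, THF, −78 °C → rt; then 7, −78 → 0 °C; aq. NH4Cl
Reagents that add atoms: none
Why: Mono-desilylation of 8 gives the lithium diynide, which should acylate only once because the chelated tetrahedral adduct of the Weinreb amide survives until work-up (Weinreb ketone synthesis); this brings in C10, C9, C3 and C4 together.

Step 6
Reactants: 10 1-[(2S,3S)-3-methyloxolan-2-yl]-5-(trimethylsilyl)penta-2,4-diyn-1-one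
Product: 11 (2R)-2-[(2S,3S)-3-methyloxolan-2-yl]-6-(trimethylsilyl)hexa-3,5-diyn-2-ol
Conditions: MeMgBr, Et2O/CH2Cl2, −78 °C; aq. NH4Cl
Reagents that add atoms: methylmagnesium bromide, C[Mg]Br
Why: Chelation-controlled Grignard 1,2-addition (Cram chelate model): magnesium bridges the ketone oxygen and O1', and methyl should add from the face of the C2'–H, which sets C11 as R.

Step 7
Reactants: 11 (2R)-2-[(2S,3S)-3-methyloxolan-2-yl]-6-(trimethylsilyl)hexa-3,5-diyn-2-ol
Product: 13 (2R,3E)-2-[(2S,3S)-3-methyloxolan-2-yl]-6-(trimethylsilyl)hex-3-en-5-yn-2-ol, via alkenylalanate 12 (not isolated)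
Conditions: NaAlH2(OCH2CH2OMe)2 (Red-Al), THF, 0 °C → rt; aq. potassium sodium tartrate
Reagents that add atoms: none
Why: Hydroxyl-directed trans-hydroalumination of the proximal triple bond through the five-membered alkoxyalanate, followed by protonolysis, should give only the (E)-alkene (Red-Al reduction of a propargylic alcohol); the silylated distal alkyne has no directing group.

Step 8
Reactants: 13 (2R,3E)-2-[(2S,3S)-3-methyloxolan-2-yl]-6-(trimethylsilyl)hex-3-en-5-yn-2-ol
Product: 14 (2R,3E)-2-[(2S,3S)-3-methyloxolan-2-yl]hex-3-en-5-yn-2-ol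
Conditions: K2CO3, MeOH, rt
Reagents that add atoms: none
Why: Carbonate-catalysed methanolysis of the alkynyl–silicon bond (protodesilylation) spares the tertiary alcohol and the (E)-alkene.

Step 9
Reactants: 15 (4S)-4-benzyl-1,3-oxazolidin-2-one, 16 (2E)-but-2-enoyl chloride
Product: 18 (4S)-4-benzyl-3-[(2E)-but-2-enoyl]-1,3-oxazolidin-2-one, via lithium oxazolidinide 17 (not isolated)
Conditions: n-BuLi, THF, −78 °C; then 16, −78 → 0 °C
Reagents that add atoms: none
Why: N-Acylation of the lithiated oxazolidinone by the acid chloride (loading of the Evans auxiliary).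

Step 10
Reactants: 18 (4S)-4-benzyl-3-[(2E)-but-2-enoyl]-1,3-oxazolidin-2-one, 19 acetaldehyde
Product: 21 (4S)-4-benzyl-3-[(2S,3R)-2-ethenyl-3-hydroxybutanoyl]-1,3-oxazolidin-2-one, via boron dienolate 20 (not isolated)
Conditions: Bu2BOTf, Et3N, CH2Cl2, −78 → 0 °C; then 19, −78 → 0 °C; pH 7 buffer, H2O2, MeOH
Reagents that add atoms: none
Why: Evans syn-aldol reaction: the (Z)-boron dienolate should react at its α-carbon through a Zimmerman–Traxler chair on the face away from the benzyl group, which sets the future C8a (2S in 21), while the syn carbinol centre is only a relay that is oxidised in step 18.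

Step 11
Reactants: 21 (4S)-4-benzyl-3-[(2S,3R)-2-ethenyl-3-hydroxybutanoyl]-1,3-oxazolidin-2-one
Product: 22 (4S)-4-benzyl-3-[(2S,3R)-3-{[tert-butyl(dimethyl)silyl]oxy}-2-ethenylbutanoyl]-1,3-oxazolidin-2-one
Conditions: TBSOTf, 2,6-lutidine, CH2Cl2, −78 → 0 °C
Reagents that add atoms: tert-butyldimethylsilyl trifluoromethanesulfonate, CC(C)(C)[Si](C)(C)OS(=O)(=O)C(F)(F)F
Why: Silylation of the secondary alcohol with a silyl triflate and a hindered base protects the future C4a oxygen and blocks retro-aldol cleavage.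

Step 12
Reactants: 22 (4S)-4-benzyl-3-[(2S,3R)-3-{[tert-butyl(dimethyl)silyl]oxy}-2-ethenylbutanoyl]-1,3-oxazolidin-2-one
Product: 23 (2R,3R)-3-{[tert-butyl(dimethyl)silyl]oxy}-2-ethenylbutan-1-ol
Conditions: LiBH4, MeOH (1 equiv), THF, 0 °C
Reagents that add atoms: none
Why: Reductive cleavage of the imide by borohydride gives the primary alcohol (future C1–O2) without touching the α-stereocentre, whose descriptor changes only by priority.

Step 13
Reactants: 23 (2R,3R)-3-{[tert-butyl(dimethyl)silyl]oxy}-2-ethenylbutan-1-ol, 24 2-methylprop-2-enoyl chloride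
Product: 25 (2R,3R)-3-{[tert-butyl(dimethyl)silyl]oxy}-2-ethenylbutyl 2-methylprop-2-enoate
Conditions: 24, Et3N, DMAP (cat.), CH2Cl2, 0 °C
Reagents that add atoms: none
Why: DMAP-catalysed esterification of the primary alcohol with the acid chloride.

Step 14
Reactants: 25 (2R,3R)-3-{[tert-butyl(dimethyl)silyl]oxy}-2-ethenylbutyl 2-methylprop-2-enoate
Product: 26 (5R)-5-[(1R)-1-{[tert-butyl(dimethyl)silyl]oxy}ethyl]-3-methyl-5,6-dihydro-2H-pyran-2-one
Conditions: second-generation Grubbs catalyst RuCl2(=CHPh)(H2IMes)(PCy3) (5 mol%), CH2Cl2 (0.01 M), 40 °C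
Reagents that add atoms: none
Why: Ring-closing metathesis of the vinyl group with the methacrylate should give the six-membered α-methyl unsaturated lactone, in which the C7=C8 alkene is necessarily cis within the ring.

Step 15
Reactants: 26 (5R)-5-[(1R)-1-{[tert-butyl(dimethyl)silyl]oxy}ethyl]-3-methyl-5,6-dihydro-2H-pyran-2-one
Product: 27 (3R,4R,5S)-5-[(1R)-1-{[tert-butyl(dimethyl)silyl]oxy}ethyl]-3,4-dihydroxy-3-methyloxan-2-one
Conditions: OsO4 (5 mol%), NMO, acetone/H2O, rt
Reagents that add atoms: osmium tetroxide, O=[Os](=O)(=O)=O; N-methylmorpholine N-oxide, C[N+]1([O-])CCOCC1; water, O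
Why: Upjohn dihydroxylation: OsO4 should add suprafacially to the lactone alkene on the face opposite the adjacent C5 side chain, setting C7 and C8 (3R,4R in 27) cis to each other and trans to that chain.

Step 16
Reactants: 27 (3R,4R,5S)-5-[(1R)-1-{[tert-butyl(dimethyl)silyl]oxy}ethyl]-3,4-dihydroxy-3-methyloxan-2-one
Product: 28 (3aR,7S,7aR)-7-[(1R)-1-{[tert-butyl(dimethyl)silyl]oxy}ethyl]-2,2,3a-trimethyl-3a,6,7,7a-tetrahydro-4H-[1,3]dioxolo[4,5-c]pyran-4-one
Conditions: Me2C(OMe)2, CSA (cat.), CH2Cl2, rt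
Reagents that add atoms: 2,2-dimethoxypropane, COC(C)(C)OC
Why: Acid-catalysed transketalisation of the cis-1,2-diol gives the cis-fused dioxolane (acetonide formation), and the secondary silyl ether tolerates catalytic acid.

Step 17
Reactants: 28 (3aR,7S,7aR)-7-[(1R)-1-{[tert-butyl(dimethyl)silyl]oxy}ethyl]-2,2,3a-trimethyl-3a,6,7,7a-tetrahydro-4H-[1,3]dioxolo[4,5-c]pyran-4-one
Product: 29 (3aR,7R,7aR)-7-[(1R)-1-hydroxyethyl]-2,2,3a-trimethyl-3a,6,7,7a-tetrahydro-4H-[1,3]dioxolo[4,5-c]pyran-4-one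
Conditions: HF·pyridine, pyridine, THF, 0 °C → rt
Reagents that add atoms: none
Why: Fluoride-mediated desilylation under buffered, non-basic conditions should spare the acetonide and avoid translactonisation.

Step 18
Reactants: 29 (3aR,7R,7aR)-7-[(1R)-1-hydroxyethyl]-2,2,3a-trimethyl-3a,6,7,7a-tetrahydro-4H-[1,3]dioxolo[4,5-c]pyran-4-one
Product: 30 (3aR,7S,7aR)-7-acetyl-2,2,3a-trimethyl-3a,6,7,7a-tetrahydro-4H-[1,3]dioxolo[4,5-c]pyran-4-one
Conditions: Dess–Martin periodinane, CH2Cl2, rt
Reagents that add atoms: none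
Why: Dess–Martin oxidation of the secondary alcohol under near-neutral conditions should give the methyl ketone (C4a, C5) without epimerising the adjacent C8a.

Step 19
Reactants: 30 (3aR,7S,7aR)-7-acetyl-2,2,3a-trimethyl-3a,6,7,7a-tetrahydro-4H-[1,3]dioxolo[4,5-c]pyran-4-one
Product: 32 (3aR,7S,7aR)-7-(hydroxymethyl)-2,2,3a-trimethyl-7,7a-dihydro-3aH-1,3-benzodioxole-4,6(5H)-dione, via lithium enolate 31 (not isolated)
Conditions: LiN(SiMe3)2 (2.2 equiv), THF, −78 → 0 °C; 1 M HCl, 0 °C
Reagents that add atoms: none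
Why: Intramolecular Claisen (Dieckmann-type) condensation: the kinetic methyl-ketone enolate (C5) should attack the lactone carbonyl (C6, no α-hydrogen), and collapse of the bridged adduct expels the C1 alkoxide, the stable 1,3-diketone enolate driving the change of lactone into carbocyclic ring A without touching a stereocentre.

Step 20
Reactants: 32 (3aR,7S,7aR)-7-(hydroxymethyl)-2,2,3a-trimethyl-7,7a-dihydro-3aH-1,3-benzodioxole-4,6(5H)-dione
Product: 33 (3aR,7S,7aR)-5-chloro-6-hydroxy-7-(hydroxymethyl)-2,2,3a-trimethyl-7,7a-dihydro-1,3-benzodioxol-4(3aH)-one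
Conditions: NCS (1.0 equiv), CH2Cl2, 0 °C
Reagents that add atoms: N-chlorosuccinimide, O=C1CCC(=O)N1Cl
Why: Electrophilic α-chlorination of the enolised 1,3-diketone at C5, the only doubly activated carbon.

Step 21
Reactants: 33 (3aR,7S,7aR)-5-chloro-6-hydroxy-7-(hydroxymethyl)-2,2,3a-trimethyl-7,7a-dihydro-1,3-benzodioxol-4(3aH)-one
Product: 34 (3aR,7S,7aR)-5-chloro-7-(hydroxymethyl)-2,2,3a-trimethyl-4-oxo-3a,4,7,7a-tetrahydro-1,3-benzodioxol-6-yl trifluoromethanesulfonate
Conditions: PhNTf2, Et3N, DMAP (cat.), CH2Cl2, 0 °C → rt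
Reagents that add atoms: N-phenylbis(trifluoromethanesulfonimide), O=S(=O)(N(c1ccccc1)S(=O)(=O)C(F)(F)F)C(F)(F)F
Why: O-Sulfonylation of the vinylogous acid (enol triflate formation) with a reagent that reacts with the enolate but not with the neutral primary alcohol should occur at the less hindered oxygen on C4a, next to C8a–H and not to quaternary C7.

Step 22
Reactants: 34 (3aR,7S,7aR)-5-chloro-7-(hydroxymethyl)-2,2,3a-trimethyl-4-oxo-3a,4,7,7a-tetrahydro-1,3-benzodioxol-6-yl trifluoromethanesulfonate, 14 (2R,3E)-2-[(2S,3S)-3-methyloxolan-2-yl]hex-3-en-5-yn-2-ol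
Product: 35 (3aR,7S,7aR)-5-chloro-7-(hydroxymethyl)-6-{(3E,5R)-5-hydroxy-5-[(2S,3S)-3-methyloxolan-2-yl]hex-3-en-1-yn-1-yl}-2,2,3a-trimethyl-7,7a-dihydro-1,3-benzodioxol-4(3aH)-one
Conditions: Pd(PPh3)4 (5 mol%), CuI (10 mol%), iPr2NH, THF, rt
Reagents that add atoms: none
Why: Sonogashira coupling of the electron-poor vinyl triflate with the terminal enyne forms C4–C4a, and the vinyl chloride, the free alcohols and the acetonide should be inert to zerovalent palladium and monovalent copper at room temperature.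

Step 23
Reactants: 35 (3aR,7S,7aR)-5-chloro-7-(hydroxymethyl)-6-{(3E,5R)-5-hydroxy-5-[(2S,3S)-3-methyloxolan-2-yl]hex-3-en-1-yn-1-yl}-2,2,3a-trimethyl-7,7a-dihydro-1,3-benzodioxol-4(3aH)-one
Product: 36 (7R,8R,8aS)-5-chloro-3-{(1E,3R)-3-hydroxy-3-[(2S,3S)-3-methyloxolan-2-yl]but-1-en-1-yl}-7-methyl-7,8-(isopropylidenedioxy)-1,7,8,8a-tetrahydro-6H-isochromen-6-one
Conditions: (Ph3P)AuNTf2 (5 mol%), CH2Cl2, rt
Reagents that add atoms: none
Why: 6-endo-dig hydroalkoxylation (cycloisomerisation) catalysed by monovalent gold: the C1 hydroxyl should add to C3, the alkyne carbon remote from the enone and so the electrophilic end of the ynenone, closing ring B, while the masked diol and the (E)-held C11 hydroxyl cannot compete.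

Step 24
Reactants: 36 (7R,8R,8aS)-5-chloro-3-{(1E,3R)-3-hydroxy-3-[(2S,3S)-3-methyloxolan-2-yl]but-1-en-1-yl}-7-methyl-7,8-(isopropylidenedioxy)-1,7,8,8a-tetrahydro-6H-isochromen-6-one
Product: 37 CNP0432723.2, (7R,8R,8aS)-5-chloro-7,8-dihydroxy-3-{(1E,3R)-3-hydroxy-3-[(2S,3S)-3-methyloxolan-2-yl]but-1-en-1-yl}-7-methyl-1,7,8,8a-tetrahydro-6H-isochromen-6-one
Conditions: TFA/H2O (9:1), 0 °C
Reagents that add atoms: none
Why: Acid hydrolysis of the isopropylidene ketal (acetonide cleavage); the vinylogous ester and the electron-poor tertiary allylic alcohol should tolerate brief cold aqueous acid, and no stereocentre is involved.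

**Compound list**

1 | L-isoleucine, (2S,3S)-2-amino-3-methylpentanoic acid | CC[C@H](C)[C@H](N)C(=O)O | starting material
2 | (2S,3S)-2-hydroxy-3-methylpentanoic acid | CC[C@H](C)[C@H](O)C(=O)O | intermediate
3 | methyl (2S,3S)-2-hydroxy-3-methylpentanoate | CC[C@H](C)[C@H](O)C(=O)OC | intermediate
4 | methyl (2S,3S)-2-(iodooxy)-3-methylpentanoate (hypoiodite) | CC[C@H](C)[C@H](OI)C(=O)OC | intermediate (not isolated)
5 | methyl (2S,3S)-2-hydroxy-5-iodo-3-methylpentanoate | ICC[C@H](C)[C@H](O)C(=O)OC | intermediate (not isolated)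
6 | methyl (2S,3S)-3-methyloxolane-2-carboxylate | C[C@H]1CCO[C@@H]1C(=O)OC | intermediate
7 | (2S,3S)-N-methoxy-N,3-dimethyloxolane-2-carboxamide | C[C@H]1CCO[C@@H]1C(=O)N(C)OC | intermediate
8 | 1,4-bis(trimethylsilyl)buta-1,3-diyne | C[Si](C)(C)C#CC#C[Si](C)(C)C | starting material
9 | lithium 4-(trimethylsilyl)buta-1,3-diyn-1-ide | [Li]C#CC#C[Si](C)(C)C | intermediate (not isolated)
10 | 1-[(2S,3S)-3-methyloxolan-2-yl]-5-(trimethylsilyl)penta-2,4-diyn-1-one | C[C@H]1CCO[C@@H]1C(=O)C#CC#C[Si](C)(C)C | intermediate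
11 | (2R)-2-[(2S,3S)-3-methyloxolan-2-yl]-6-(trimethylsilyl)hexa-3,5-diyn-2-ol | C[C@H]1CCO[C@@H]1[C@](C)(O)C#CC#C[Si](C)(C)C | intermediate
12 | sodium alkenylalanate: five-membered O–Al–C9=C10–C11 ring from 11, aluminium bearing two 2-methoxyethoxy groups | [Na+].COCCO[Al-]1(OCCOC)O[C@@](C)([C@H]2OCC[C@@H]2C)C=C1C#C[Si](C)(C)C | intermediate (not isolated)
13 | (2R,3E)-2-[(2S,3S)-3-methyloxolan-2-yl]-6-(trimethylsilyl)hex-3-en-5-yn-2-ol | C[C@H]1CCO[C@@H]1[C@](C)(O)/C=C/C#C[Si](C)(C)C | intermediate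
14 | (2R,3E)-2-[(2S,3S)-3-methyloxolan-2-yl]hex-3-en-5-yn-2-ol | C[C@H]1CCO[C@@H]1[C@](C)(O)/C=C/C#C | intermediate
15 | (4S)-4-benzyl-1,3-oxazolidin-2-one | O=C1OC[C@H](Cc2ccccc2)N1 | starting material
16 | (2E)-but-2-enoyl chloride | C/C=C/C(Cl)=O | starting material
17 | N-lithio-(4S)-4-benzyl-1,3-oxazolidin-2-one | [Li]N1[C@@H](Cc2ccccc2)COC1=O | intermediate (not isolated)
18 | (4S)-4-benzyl-3-[(2E)-but-2-enoyl]-1,3-oxazolidin-2-one | C/C=C/C(=O)N1[C@@H](Cc2ccccc2)COC1=O | intermediate
19 | acetaldehyde | CC=O | starting material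
20 | (Z)-dibutylboron dienolate of 18 | C=C/C=C(\OB(CCCC)CCCC)N1[C@@H](Cc2ccccc2)COC1=O | intermediate (not isolated)
21 | (4S)-4-benzyl-3-[(2S,3R)-2-ethenyl-3-hydroxybutanoyl]-1,3-oxazolidin-2-one | C[C@@H](O)[C@H](C=C)C(=O)N1[C@@H](Cc2ccccc2)COC1=O | intermediate
22 | (4S)-4-benzyl-3-[(2S,3R)-3-{[tert-butyl(dimethyl)silyl]oxy}-2-ethenylbutanoyl]-1,3-oxazolidin-2-one | C[C@@H](O[Si](C)(C)C(C)(C)C)[C@H](C=C)C(=O)N1[C@@H](Cc2ccccc2)COC1=O | intermediate
23 | (2R,3R)-3-{[tert-butyl(dimethyl)silyl]oxy}-2-ethenylbutan-1-ol | C[C@@H](O[Si](C)(C)C(C)(C)C)[C@H](C=C)CO | intermediate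
24 | 2-methylprop-2-enoyl chloride | C=C(C)C(Cl)=O | starting material
25 | (2R,3R)-3-{[tert-butyl(dimethyl)silyl]oxy}-2-ethenylbutyl 2-methylprop-2-enoate | C[C@@H](O[Si](C)(C)C(C)(C)C)[C@H](C=C)COC(=O)C(C)=C | intermediate
26 | (5R)-5-[(1R)-1-{[tert-butyl(dimethyl)silyl]oxy}ethyl]-3-methyl-5,6-dihydro-2H-pyran-2-one | C[C@@H](O[Si](C)(C)C(C)(C)C)[C@H]1COC(=O)C(C)=C1 | intermediate
27 | (3R,4R,5S)-5-[(1R)-1-{[tert-butyl(dimethyl)silyl]oxy}ethyl]-3,4-dihydroxy-3-methyloxan-2-one | C[C@@H](O[Si](C)(C)C(C)(C)C)[C@H]1COC(=O)[C@](C)(O)[C@@H]1O | intermediate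
28 | (3aR,7S,7aR)-7-[(1R)-1-{[tert-butyl(dimethyl)silyl]oxy}ethyl]-2,2,3a-trimethyl-3a,6,7,7a-tetrahydro-4H-[1,3]dioxolo[4,5-c]pyran-4-one | C[C@@H](O[Si](C)(C)C(C)(C)C)[C@H]1COC(=O)[C@]2(C)OC(C)(C)O[C@H]12 | intermediate
29 | (3aR,7R,7aR)-7-[(1R)-1-hydroxyethyl]-2,2,3a-trimethyl-3a,6,7,7a-tetrahydro-4H-[1,3]dioxolo[4,5-c]pyran-4-one | C[C@@H](O)[C@H]1COC(=O)[C@]2(C)OC(C)(C)O[C@H]12 | intermediate
30 | (3aR,7S,7aR)-7-acetyl-2,2,3a-trimethyl-3a,6,7,7a-tetrahydro-4H-[1,3]dioxolo[4,5-c]pyran-4-one | CC(=O)[C@H]1COC(=O)[C@]2(C)OC(C)(C)O[C@H]12 | intermediate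
31 | lithium enolate of 30 on the methyl side | [Li]OC(=C)[C@H]1COC(=O)[C@]2(C)OC(C)(C)O[C@H]12 | intermediate (not isolated)
32 | (3aR,7S,7aR)-7-(hydroxymethyl)-2,2,3a-trimethyl-7,7a-dihydro-3aH-1,3-benzodioxole-4,6(5H)-dione | OC[C@@H]1C(=O)CC(=O)[C@]2(C)OC(C)(C)O[C@H]12 | intermediate
33 | (3aR,7S,7aR)-5-chloro-6-hydroxy-7-(hydroxymethyl)-2,2,3a-trimethyl-7,7a-dihydro-1,3-benzodioxol-4(3aH)-one (drawn as the C4a enol) | OC[C@@H]1C(O)=C(Cl)C(=O)[C@]2(C)OC(C)(C)O[C@H]12 | intermediate
34 | (3aR,7S,7aR)-5-chloro-7-(hydroxymethyl)-2,2,3a-trimethyl-4-oxo-3a,4,7,7a-tetrahydro-1,3-benzodioxol-6-yl trifluoromethanesulfonate | OC[C@@H]1C(OS(=O)(=O)C(F)(F)F)=C(Cl)C(=O)[C@]2(C)OC(C)(C)O[C@H]12 | intermediate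
35 | (3aR,7S,7aR)-5-chloro-7-(hydroxymethyl)-6-{(3E,5R)-5-hydroxy-5-[(2S,3S)-3-methyloxolan-2-yl]hex-3-en-1-yn-1-yl}-2,2,3a-trimethyl-7,7a-dihydro-1,3-benzodioxol-4(3aH)-one | OC[C@@H]1C(C#C/C=C/[C@@](C)(O)[C@H]3OCC[C@@H]3C)=C(Cl)C(=O)[C@]2(C)OC(C)(C)O[C@H]12 | intermediate
36 | (7R,8R,8aS)-5-chloro-3-{(1E,3R)-3-hydroxy-3-[(2S,3S)-3-methyloxolan-2-yl]but-1-en-1-yl}-7-methyl-7,8-(isopropylidenedioxy)-1,7,8,8a-tetrahydro-6H-isochromen-6-one (7,8-acetonide of 37) | C[C@H]1CCO[C@@H]1[C@](C)(O)/C=C/C1=CC2=C(Cl)C(=O)[C@]3(C)OC(C)(C)O[C@@H]3[C@@H]2CO1 | intermediate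
37 | CNP0432723.2, (7R,8R,8aS)-5-chloro-7,8-dihydroxy-3-{(1E,3R)-3-hydroxy-3-[(2S,3S)-3-methyloxolan-2-yl]but-1-en-1-yl}-7-methyl-1,7,8,8a-tetrahydro-6H-isochromen-6-one | C[C@H]1CCO[C@@H]1[C@](C)(O)/C=C/C1=CC2=C(Cl)C(=O)[C@](C)(O)[C@H](O)[C@@H]2CO1 | target

**Step count and weak points**

Total step count: 24. Longest linear sequence: 16 steps (steps 9–24, from 15); the oxolane branch is 8 steps (steps 1–8) before the coupling.

Steps most likely to fail:

1. Step 3 (key step). β-Scission of the alkoxy radical with loss of a sec-butyl radical, or hydrogen return, may outrun the slow abstraction from a primary C–H bond, and the ether may be over-oxidised next to oxygen. Fallback: the same O1'–C5' bond is made through a nitrogen-radical relay followed by exchange of nitrogen for oxygen. Setting out from 1, N-chlorination with tBuOCl should give (2S,3S)-2-(chloroamino)-3-methylpentanoic acid F1. Photolysis in H2SO4 (Hofmann–Löffler–Freytag reaction: aminium radical, 1,5-hydrogen transfer from C5', chlorine transfer) should give (2S,3S)-2-amino-5-chloro-3-methylpentanoic acid F2. Diazotisation in aqueous acid with retention should give (2S,3S)-5-chloro-2-hydroxy-3-methylpentanoic acid F3, and Fischer esterification the ester methyl (2S,3S)-5-chloro-2-hydroxy-3-methylpentanoate F4. K2CO3 with NaI in DMF should then close the ether in a 5-exo-tet displacement, which comes back to the route at 6.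

2. Step 19. Enolisation toward C8a instead of the methyl group, followed by β-elimination of the lactone or acetonide oxygen or by epimerisation, may compete, and strain in the bridged tetrahedral adduct may stop the acyl transfer. Fallback: the lactone is opened before the ketone is unmasked, and ring A is closed by an unstrained open-chain Claisen acylation. Setting out from 28, Me(MeO)NH·HCl with AlMe3 should open the lactone to the C1-hydroxy Weinreb amide F5. Neutral PMB transfer (PMB trichloroacetimidate, cat. La(OTf)3) should give the C1 PMB ether F6, and HF·pyridine should free the secondary alcohol F7. Dess–Martin oxidation should give the methyl ketone F8, and LiN(SiMe3)2 should close ring A onto the Weinreb amide to give the diketone PMB ether F9. DDQ removes the PMB group, which comes back to the route at 32.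

3. Step 21. Sulfonylation may take place at the oxygen on C6 instead of C4a, giving the transposed enone after coupling, and some triflation of the primary alcohol is possible. Fallback: 1,2-addition with carbonyl transposition replaces the cross-coupling and uses the opposite enol derivative. Setting out from 33, O-methylation with Me3SiCHN2 in MeOH and separation should give the C6 methyl enol ether F10. The dilithio derivative of 14 (n-BuLi, CeCl3, with one further equivalent of base for the C1 hydroxyl) should add to the C4a ketone to give the tertiary propargylic carbinol F11 as a mixture of epimers at the new carbinol carbon. Cold dilute HCl should hydrolyse the enol ether with loss of water (Stork–Danheiser transposition), which comes back to the route at 35.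

**Further compounds**

F1 | step 3 | (2S,3S)-2-(chloroamino)-3-methylpentanoic acid | CC[C@H](C)[C@H](NCl)C(=O)O
F2 | step 3 | (2S,3S)-2-amino-5-chloro-3-methylpentanoic acid | ClCC[C@H](C)[C@H](N)C(=O)O
F3 | step 3 | (2S,3S)-5-chloro-2-hydroxy-3-methylpentanoic acid | ClCC[C@H](C)[C@H](O)C(=O)O
F4 | step 3 | methyl (2S,3S)-5-chloro-2-hydroxy-3-methylpentanoate | ClCC[C@H](C)[C@H](O)C(=O)OC
F5 | step 19 | (4R,5R)-5-[(2S,3R)-3-{[tert-butyl(dimethyl)silyl]oxy}-1-hydroxybutan-2-yl]-N-methoxy-N,2,2,4-tetramethyl-1,3-dioxolane-4-carboxamide | CON(C)C(=O)[C@]1(C)OC(C)(C)O[C@@H]1[C@H](CO)[C@@H](C)O[Si](C)(C)C(C)(C)C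
F6 | step 19 | 4-methoxybenzyl ether of F5 at the primary (C1) hydroxyl | CON(C)C(=O)[C@]1(C)OC(C)(C)O[C@@H]1[C@H](COCc2ccc(OC)cc2)[C@@H](C)O[Si](C)(C)C(C)(C)C
F7 | step 19 | desilylated F6, free secondary (C4a) alcohol | CON(C)C(=O)[C@]1(C)OC(C)(C)O[C@@H]1[C@H](COCc2ccc(OC)cc2)[C@@H](C)O
F8 | step 19 | methyl ketone from F7 (C4a ketone, C6 Weinreb amide, C1 PMB ether) | CON(C)C(=O)[C@]1(C)OC(C)(C)O[C@@H]1[C@H](COCc2ccc(OC)cc2)C(C)=O
F9 | step 19 | 4-methoxybenzyl ether of 32 at the C1 hydroxyl | COc1ccc(COC[C@@H]2C(=O)CC(=O)[C@]3(C)OC(C)(C)O[C@H]23)cc1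
F10 | step 21 | (3aR,7S,7aR)-5-chloro-7-(hydroxymethyl)-4-methoxy-2,2,3a-trimethyl-7,7a-dihydro-1,3-benzodioxol-6(3aH)-one (C6 methyl enol ether of 33) | OC[C@@H]1C(=O)C(Cl)=C(OC)[C@]2(C)OC(C)(C)O[C@H]12
F11 | step 21 | 1,2-adduct of the acetylide of 14 to the C4a ketone of F10 (tertiary propargylic carbinol, both epimers at C4a) | OC[C@@H]1C(O)(C#C/C=C/[C@@](C)(O)[C@H]3OCC[C@@H]3C)C(Cl)=C(OC)[C@]2(C)OC(C)(C)O[C@H]12
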